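**Strategy.** The flavone is disconnected at the O1–C2 bond of ring C. A 6-endo-dig iodocyclization of 1-(pentamethoxyphenyl)-3-phenylprop-2-yn-1-one closes the pyranone and places iodine at C3 in one operation. The step exploits the fully oxygenated ring A: C5 and C8a, the two carbons flanking C4a, both carry oxygen, so the acyl group sits between two equivalent methoxy groups and either closure gives the same chromone. The ynone comes from lithiated pentamethoxybenzene and a phenylpropiolic Weinreb amide. The C3 iodide is then exchanged for methoxy and the peri C5 ether is cleaved selectively.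

Key step: step 6

Remark: the target and all isolated compounds are achiral; the tetrahedral adduct 11 forms as a racemate and collapses to the achiral ketone 12.

**Step 1**
Reactants: 1 3,4,5-trimethoxyphenol
Product: 2 1,2,3,5-tetramethoxybenzene
Conditions: MeI, K2CO3, acetone, reflux
Reagents that add atoms: iodomethane, CI
Why: Williamson ether synthesis, in which the phenoxide formed with K2CO3 displaces iodide from iodomethane and no other nucleophilic site is present.

**Step 2**
Reactants: 2 1,2,3,5-tetramethoxybenzene
Product: 5 2,3,4,6-tetramethoxyphenol, via 2,3,4,6-tetramethoxyphenyllithium 3 (not isolated), via lithium aryltrimethoxyborate 4 (not isolated)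
Conditions: n-BuLi, THF, 0 °C → rt; B(OMe)3, −78 °C → rt; AcOH, 30% H2O2, 0 °C
Reagents that add atoms: hydrogen peroxide, OO
Why: Directed ortho-lithiation removes one of the two equivalent ring protons, each flanked by two methoxy groups, and borate trapping followed by peroxide-induced 1,2-migration of the aryl group from boron to oxygen (boronate oxidation) should deliver the phenol.

**Step 3**
Reactants: 5 2,3,4,6-tetramethoxyphenol
Product: 6 pentamethoxybenzene
Conditions: MeI, K2CO3, DMF, 40 °C
Reagents that add atoms: iodomethane, CI
Why: Williamson ether synthesis on a hindered but acidic phenol, for which the polar aprotic solvent should ensure complete O-methylation.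

**Step 4**
Reactants: 7 3-phenylprop-2-ynoic acid (phenylpropiolic acid)
Product: 9 N-methoxy-N-methyl-3-phenylprop-2-ynamide, via 3-phenylprop-2-ynoyl chloride 8 (not isolated)
Conditions: (COCl)2, cat. DMF, CH2Cl2, 0 °C → rt; concentrate; then MeNHOMe·HCl, K2CO3, H2O/CH2Cl2, 0 °C
Reagents that add atoms: N,O-dimethylhydroxylamine hydrochloride, CNOC.Cl
Why: Acyl chloride formation under DMF catalysis followed by Schotten–Baumann amidation is the standard way to a Weinreb amide, and the cold two-phase conditions should keep the amine from adding to the triple bond in conjugate fashion.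

**Step 5**
Reactants: 6 pentamethoxybenzene; 9 N-methoxy-N-methyl-3-phenylprop-2-ynamide
Product: 12 1-(2,3,4,5,6-pentamethoxyphenyl)-3-phenylprop-2-yn-1-one, via pentamethoxyphenyllithium 10 (not isolated), via lithium hemiaminal alkoxide 11 (not isolated)
Conditions: n-BuLi, TMEDA, THF, 0 °C; then 9, −78 °C; cold 1 M HCl quench
Reagents that add atoms: none
Why: Directed ortho-lithiation at the only ring C–H followed by Weinreb ketone synthesis, in which the chelated adduct 11 cannot collapse before the quench, so over-addition is excluded, and the acidic quench protonates the released amine before it can add to the ynone.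

**Step 6**
Reactants: 12 1-(2,3,4,5,6-pentamethoxyphenyl)-3-phenylprop-2-yn-1-one
Product: 14 3-iodo-5,6,7,8-tetramethoxy-2-phenyl-4H-chromen-4-one (3-iodo-5,6,7,8-tetramethoxyflavone), via O1-methyloxonium chloride 13 (not isolated)
Conditions: ICl (1.2 equiv), CH2Cl2, −78 °C → rt; aq. Na2S2O3 work-up
Reagents that add atoms: iodine monochloride, ClI
Why: Iodine monochloride should deliver electrophilic iodine to the triple bond of 12, and one of the two equivalent ortho methoxy oxygens attacks the phenyl-bearing β-carbon anti to iodine, forming the O1–C2 bond and the methyloxonium salt 13; chloride then removes the O-methyl group by SN2 displacement as chloromethane and leaves the neutral pyranone with iodine at C3. The closest known reaction type is the iodine monochloride-induced cyclization of ortho-methoxyaryl alkynyl ketones to 3-iodochromones (electrophilic iodocyclization with dealkylation). Ring C is closed in the 6-endo-dig mode. No stereocentre is formed. The step needs 6-endo over 5-exo closure, which the ynone polarization secures because the carbonyl withdraws density from the α-carbon while the phenyl group stabilizes positive charge at the β-carbon; it also needs a single constitutional outcome, which the mirror symmetry of the pentamethoxyphenyl group secures, since both ortho ethers lead to the same product. Ring A carries no C–H bond, so ring iodination cannot compete.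

**Step 7**
Reactants: 14 3-iodo-5,6,7,8-tetramethoxy-2-phenyl-4H-chromen-4-one
Product: 15 3,5,6,7,8-pentamethoxy-2-phenyl-4H-chromen-4-one (3,5,6,7,8-pentamethoxyflavone)
Conditions: CuI (10 mol%), 1,10-phenanthroline (20 mol%), Cs2CO3, MeOH/toluene, 100 °C, sealed tube
Reagents that add atoms: methanol, CO
Why: Ullmann-type copper-catalysed C–O coupling of the C3 vinyl iodide with methanol should replace iodine by methoxy, the electron-poor α-iodoenone being well suited to oxidative addition and the aryl methyl ethers being inert.

**Step 8**
Reactants: 15 3,5,6,7,8-pentamethoxy-2-phenyl-4H-chromen-4-one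
Product: 17 5-hydroxy-3,6,7,8-tetramethoxy-2-phenyl-4H-chromen-4-one (5-hydroxy-3,6,7,8-tetramethoxyflavone), via C5 dichloroboryl ether 16 (not isolated)
Conditions: BCl3 (1.5 equiv), CH2Cl2, −78 °C → 0 °C; then H2O
Reagents that add atoms: none
Why: Chelation-controlled Lewis acid ether cleavage, in which BCl3 bound to the C4 carbonyl oxygen activates the peri C5 methoxy group, chloride removes its methyl group to give the six-membered boron chelate 16, and the C3, C6, C7 and C8 ethers should survive at low temperature with a limited amount of reagent.

**Compound list**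
1 | 3,4,5-trimethoxyphenol | COc1cc(O)cc(OC)c1OC | starting material
2 | 1,2,3,5-tetramethoxybenzene | COc1cc(OC)c(OC)c(OC)c1 | intermediate
3 | (2,3,4,6-tetramethoxyphenyl)lithium (not isolated) | [Li]c1c(OC)cc(OC)c(OC)c1OC | intermediate
4 | lithium trimethoxy(2,3,4,6-tetramethoxyphenyl)borate (not isolated) | [Li+].CO[B-](OC)(OC)c1c(OC)cc(OC)c(OC)c1OC | intermediate
5 | 2,3,4,6-tetramethoxyphenol | COc1cc(OC)c(OC)c(OC)c1O | intermediate
6 | pentamethoxybenzene | COc1cc(OC)c(OC)c(OC)c1OC | intermediate
7 | 3-phenylprop-2-ynoic acid (phenylpropiolic acid) | OC(=O)C#Cc1ccccc1 | starting material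
8 | 3-phenylprop-2-ynoyl chloride (not isolated) | ClC(=O)C#Cc1ccccc1 | intermediate
9 | N-methoxy-N-methyl-3-phenylprop-2-ynamide | CON(C)C(=O)C#Cc1ccccc1 | intermediate
10 | (2,3,4,5,6-pentamethoxyphenyl)lithium (not isolated) | [Li]c1c(OC)c(OC)c(OC)c(OC)c1OC | intermediate
11 | racemic lithium 1-[methoxy(methyl)amino]-1-(2,3,4,5,6-pentamethoxyphenyl)-3-phenylprop-2-yn-1-olate (not isolated) | CON(C)C(O[Li])(C#Cc1ccccc1)c1c(OC)c(OC)c(OC)c(OC)c1OC | intermediate
12 | 1-(2,3,4,5,6-pentamethoxyphenyl)-3-phenylprop-2-yn-1-one | COc1c(OC)c(OC)c(C(=O)C#Cc2ccccc2)c(OC)c1OC | intermediate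
13 | 3-iodo-5,6,7,8-tetramethoxy-1-methyl-4-oxo-2-phenyl-4H-chromen-1-ium chloride (not isolated) | COc1c(OC)c(OC)c2C(=O)C(I)=C(c3ccccc3)[O+](C)c2c1OC.[Cl-] | intermediate
14 | 3-iodo-5,6,7,8-tetramethoxy-2-phenyl-4H-chromen-4-one | COc1c(OC)c(OC)c2c(=O)c(I)c(-c3ccccc3)oc2c1OC | intermediate
15 | 3,5,6,7,8-pentamethoxy-2-phenyl-4H-chromen-4-one | COc1c(OC)c(OC)c2c(=O)c(OC)c(-c3ccccc3)oc2c1OC | intermediate
16 | 5-(dichloroboryloxy)-3,6,7,8-tetramethoxy-2-phenyl-4H-chromen-4-one (not isolated) | COc1c(OC)c(OB(Cl)Cl)c2c(=O)c(OC)c(-c3ccccc3)oc2c1OC | intermediate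
17 | 5-hydroxy-3,6,7,8-tetramethoxy-2-phenyl-4H-chromen-4-one (5-hydroxy-3,6,7,8-tetramethoxyflavone) | COc1c(OC)c(O)c2c(=O)c(OC)c(-c3ccccc3)oc2c1OC | target

**Step count.** Total steps: 8. Longest linear sequence: 7 steps (steps 1, 2, 3, 5, 6, 7 and 8 from 3,4,5-trimethoxyphenol); step 4 is the side branch.

**Steps most likely to fail**

Step 6. The electrophile may add across the triple bond without ring closure, the closure may go 5-exo, or the very electron-rich ring A may be attacked at an ipso position and oxidized. The fallback gives up the iodocyclization and builds ring C by classical condensation. It sets out from 6: Friedel–Crafts acylation with methoxyacetyl chloride and AlCl3 in Et2O, with chelation-driven loss of one ortho methyl group, should give 1-(2-hydroxy-3,4,5,6-tetramethoxyphenyl)-2-methoxyethan-1-one F1. Allan–Robinson condensation of this ketone with benzoic anhydride and potassium benzoate at about 180 °C, followed by brief treatment with ethanolic KOH, should form the pyranone with the C3 methoxy group already in place. The fallback comes back to the route at 15.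

Step 7. Reductive loss of iodine may outrun the coupling, or methoxide may add at C2 and open the pyranone ring. The fallback reverses the polarity at C3 and sets out from 14. Iodine–magnesium exchange with iPrMgCl·LiCl in THF at −40 °C should give 3-(chloromagnesio)-5,6,7,8-tetramethoxy-2-phenyl-4H-chromen-4-one F2. Trapping with B(OMe)3 should give dimethyl (5,6,7,8-tetramethoxy-4-oxo-2-phenyl-4H-chromen-3-yl)boronate F3, and oxidation with H2O2 in AcOH at 0 °C should give 3-hydroxy-5,6,7,8-tetramethoxy-2-phenyl-4H-chromen-4-one F4. Methylation of this flavonol with MeI and K2CO3 in acetone comes back to the route at 15.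

Step 5. The aryllithium may add to the triple bond of the amide in conjugate fashion, or the released amine may add to the ynone during work-up. The fallback replaces the acylation by aldehyde addition and oxidation and sets out from 6. Lithiation as in step 5 gives 10, and addition of commercial 3-phenylprop-2-ynal at −78 °C should give racemic 1-(2,3,4,5,6-pentamethoxyphenyl)-3-phenylprop-2-yn-1-ol F5. Oxidation of this alcohol with MnO2 in CH2Cl2 at rt comes back to the route at 12.

**Further compounds**
F1 | step 6 | 1-(2-hydroxy-3,4,5,6-tetramethoxyphenyl)-2-methoxyethan-1-one | COCC(=O)c1c(O)c(OC)c(OC)c(OC)c1OC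
F2 | step 7 | 3-(chloromagnesio)-5,6,7,8-tetramethoxy-2-phenyl-4H-chromen-4-one | COc1c(OC)c(OC)c2c(=O)c([Mg]Cl)c(-c3ccccc3)oc2c1OC
F3 | step 7 | dimethyl (5,6,7,8-tetramethoxy-4-oxo-2-phenyl-4H-chromen-3-yl)boronate | COB(OC)c1c(-c2ccccc2)oc2c(OC)c(OC)c(OC)c(OC)c2c1=O
F4 | step 7 | 3-hydroxy-5,6,7,8-tetramethoxy-2-phenyl-4H-chromen-4-one | COc1c(OC)c(OC)c2c(=O)c(O)c(-c3ccccc3)oc2c1OC
F5 | step 5 | racemic 1-(2,3,4,5,6-pentamethoxyphenyl)-3-phenylprop-2-yn-1-ol | COc1c(OC)c(OC)c(C(O)C#Cc2ccccc2)c(OC)c1OC
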